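**Retrosynthetic overview**
1. Cembrane numbering is used: C1 is the CH shared by macrocycle and lactone, C3 the lactone O–CH, C4 the methyl carbinol, C15 the lactone CH–CH3. The strategy rests on one feature: C1–C5, C14 and C15–C18 make up a p-menthane that lacks only the C5–C14 bond, and its C1/C3 cis and C3–O/C4–O cis relations are those of a cis-carveol syn-epoxide.
2. The C7 hydroperoxide and C8=C19 methylene come from a Schenck ene reaction on an E-C7=C8 macrocycle. The 14-membered ring is closed at C6–C7 by intramolecular B-alkyl Suzuki coupling. C12–C13 comes from an intermolecular B-alkyl Suzuki coupling with a seven-carbon bromo-iodo-diene staple, and the C11/C12 oxirane from Shi epoxidation.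
3. The divinyl lactone comes from a lactone dialdehyde, which comes from ozonolysis of the C5=C14 alkene of a bridged bicyclic lactone built on (R)-carvone.
4. Ring order: carvone carbocycle (bought), six-membered lactone bridged across it, carbocycle cut open, oxirane added, 14-membered ring last.

Key step: step 8

Remark on the chemistry: the hydroboration of step 5 is not expected to control C15, so compounds 7 to 15 are C15 epimer mixtures and their SMILES leave C15 undefined; the mixture converges in step 10. In step 5 both hydroxyl groups are assumed to be carried as O-borinates in the flask.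

**Lactone fragment**

Step 1
Reactants: 1 (R)-(−)-carvone
Product: 2 (1R,5R)-cis-carveol
Conditions: NaBH4, CeCl3·7H2O, MeOH, −78 → 0 °C
Reagents that add atoms: none
Why: Luche 1,2-reduction, in which axial hydride delivery to the enone carbonyl should place the new C3 hydroxyl equatorial and therefore cis to the C1 isopropenyl group.

Step 2
Reactants: 2 (1R,5R)-cis-carveol
Product: 3 cis-carveol syn-epoxide (C4/C5 oxirane on the face of the C3 hydroxyl)
Conditions: VO(acac)2 (cat.), t-BuOOH, CH2Cl2, 0 °C → rt
Reagents that add atoms: tert-butyl hydroperoxide, CC(C)(C)OO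
Why: hydroxyl-directed vanadium-catalysed epoxidation, in which the vanadate ester of the C3 alcohol should deliver oxygen to the same face of the ring alkene (C4–O cis to C3–O) and leave the undirected isopropenyl alkene alone.

Step 3
Reactants: 3 cis-carveol syn-epoxide
Product: 4 C5 phenylselanyl diol (selenium trans to the C4 hydroxyl)
Conditions: (PhSe)2, NaBH4, EtOH, rt → 78 °C
Reagents that add atoms: diphenyl diselenide, c1ccccc1[Se][Se]c1ccccc1
Why: SN2 epoxide opening by phenylselenolate at the secondary carbon C5, which is also the trans-diaxial (Fürst–Plattner) mode through the chair that keeps the isopropenyl group and the C3 hydroxyl equatorial, so the C4–O bond and its configuration are kept.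

Step 4
Reactants: 4 C5 phenylselanyl diol
Product: 6 allylic cis-diol (p-mentha-5,8-diene-1,2-cis-diol), via selenoxide 5 (not isolated)
Conditions: 30% H2O2, pyridine, THF, 0 °C → rt
Reagents that add atoms: none
Why: selenide oxidation followed by selenoxide syn-elimination, which can only run toward C14 because C4 carries no hydrogen, so the C5=C14 alkene should form without touching a stereocentre.

Step 5
Reactants: 6 allylic cis-diol
Product: 8 triol (C16 primary alcohol; C15 epimers), via borane 7 (not isolated)
Conditions: 9-BBN (3.5 equiv), THF, 0 °C → rt; then NaOH, H2O2, 0 °C → rt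
Reagents that add atoms: hydrogen peroxide, OO
Why: anti-Markovnikov hydroboration–oxidation, in which 9-BBN should react with the 1,1-disubstituted isopropenyl group far faster than with the ring cis-alkene; the new C15 centre is not controlled here and is corrected in step 10.

Step 6
Reactants: 8 triol
Product: 11 bridged hydroxy lactone (2-oxabicyclo[3.3.1]non-6-en-3-one skeleton; C15 epimers), via hydroxy aldehyde 9 (not isolated), via lactol 10 (not isolated)
Conditions: TEMPO (cat.), PhI(OAc)2, CH2Cl2, rt
Reagents that add atoms: none
Why: TEMPO oxidative lactonization, in which the oxoammonium species should oxidise only the primary alcohol, the aldehyde is trapped by the cis C3 hydroxyl as the bridged lactol, and this is oxidised on to the δ-lactone while the tertiary C4 alcohol stays inert.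

Step 7
Reactants: 11 bridged hydroxy lactone
Product: 12 silylated bridged lactone (C4 triethylsilyl ether; C15 epimers)
Conditions: Et3SiOTf, 2,6-lutidine, CH2Cl2, −78 → 0 °C
Reagents that add atoms: triethylsilyl trifluoromethanesulfonate, CC[Si](CC)(CC)OS(=O)(=O)C(F)(F)F
Why: silyl triflate silylation of a hindered tertiary alcohol, which removes the free hydroxyl next to the future C5 aldehyde and builds the steric bias used in step 15.

Step 8
Reactants: 12 silylated bridged lactone
Product: 14 lactone dialdehyde (C14 aldehyde on C1 and C5 aldehyde on C4; C15 epimers), via ozonide 13 (not isolated)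
Conditions: O3, CH2Cl2, −78 °C; then PPh3, −78 °C → rt
Reagents that add atoms: ozone, [O-][O+]=O
Why: Ozone adds to the cis-disubstituted C5=C14 alkene by 1,3-dipolar cycloaddition, the primary ozonide cycloreverts to an aldehyde and a carbonyl oxide that recombine to the secondary ozonide 13, and PPh3 reduces this to the two aldehydes. The closest known reaction type is the ozonolytic ring opening of a chiral-pool terpene cycloalkene. No ring is closed and no stereocentre is created: the six-membered carbocycle is opened, so the bridged bicycle becomes a monocyclic δ-lactone that can relax to a chair with C14 and C4 equatorial and, after step 10, the C15 methyl equatorial as well. The step needs chemoselectivity, which is secured because the isopropenyl alkene has already been used up in the lactone and C5=C14 is the only alkene left. It also needs configurational integrity: none of C1, C3, C4 or C15 is a cleaved carbon, C4 has no α-hydrogen, and enolisation of the C14 aldehyde at C1 could only return the wanted equatorial isomer. The two new termini differ strongly in hindrance (C5 on the quaternary silyloxy carbon, C14 on a ring CH), and this difference is what the ordered double Suzuki stapling relies on.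

Step 9
Reactants: 14 lactone dialdehyde
Product: 15 divinyl lactone as C15 epimer mixture
Conditions: CH2I2, Zn, Ti(OiPr)4, THF, rt
Reagents that add atoms: diiodomethane, ICI
Why: Takai methylenation with a non-basic zinc/titanium methylene reagent, which should convert both aldehydes (bringing in C13 and C6) without enolising the C14 aldehyde toward an intramolecular aldol and without attacking the lactone.

Step 10
Reactants: 15 divinyl lactone as C15 epimer mixture
Product: 16 (15S)-divinyl lactone (all-equatorial δ-lactone)
Conditions: DBU, toluene, 80 °C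
Reagents that add atoms: none
Why: base-mediated epimerisation through the lactone enolate, under thermodynamic control, should converge the mixture on the isomer with the C15 methyl trans to the C1 vinyl group, where all three lactone substituents are equatorial.

**Staple**

Step 11
Reactants: 17 1-(trimethylsilyl)propyne; 18 1-bromo-2-butyne
Product: 20 1-(trimethylsilyl)hepta-1,5-diyne, via lithiopropyne 19 (not isolated)
Conditions: n-BuLi, THF, −78 → −20 °C; then 18, −78 °C → rt
Reagents that add atoms: none
Why: propargylic lithiation of the silylpropyne and SN2 alkylation with the primary propargylic bromide, the silyl group steering the anion to react at its propargylic carbon.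

Step 12
Reactants: 20 1-(trimethylsilyl)hepta-1,5-diyne
Product: 21 hepta-1,5-diyne
Conditions: K2CO3, MeOH, rt
Reagents that add atoms: none
Why: methanolysis of the alkynyl C–Si bond (protodesilylation) should free the terminal alkyne; the volatile diyne is carried on as a solution.

Step 13
Reactants: 21 hepta-1,5-diyne
Product: 23 (E)-1-bromo-2-methylhept-1-en-5-yne, via alkenylalane 22 (not isolated)
Conditions: AlMe3, Cp2ZrCl2 (cat.), CH2Cl2, 0 °C → rt; then NBS, THF, −78 → 0 °C
Reagents that add atoms: trimethylaluminium, C[Al](C)C; N-bromosuccinimide, BrN1C(=O)CCC1=O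
Why: zirconium-catalysed methylalumination (Negishi carboalumination), in which syn addition of methyl and aluminium to the terminal alkyne (aluminium at the terminus) and bromodealumination with retention should fix the E geometry, the internal alkyne reacting more slowly.

Step 14
Reactants: 23 (E)-1-bromo-2-methylhept-1-en-5-yne
Product: 25 (1E,5E)-1-bromo-6-iodo-2-methylhepta-1,5-diene, via alkenylzirconocene 24 (not isolated)
Conditions: Cp2Zr(H)Cl (2 equiv), THF, rt → 50 °C; then I2, 0 °C
Reagents that add atoms: iodine, II
Why: hydrozirconation–iodination, in which syn addition of Zr–H to the 2-alkyne, equilibrated by excess reagent so that zirconium sits on the methyl-bearing carbon, and iododezirconation with retention should give the E-iodoalkene, the trisubstituted bromoalkene being much slower toward the hydride.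

**Union and endgame**

Step 15
Reactants: 16 (15S)-divinyl lactone; 25 (1E,5E)-1-bromo-6-iodo-2-methylhepta-1,5-diene
Product: 27 seco-diene bromide, via alkylborane 26 (not isolated)
Conditions: 9-BBN (1.05 equiv), THF, 0 °C → rt; then 25, Pd(dppf)Cl2 (cat.), AsPh3, Cs2CO3, DMF/H2O, rt
Reagents that add atoms: none
Why: B-alkyl Suzuki–Miyaura coupling, in which 9-BBN should select the C13=C14 vinyl group on the ring CH over the vinyl group flanked by the quaternary silyloxy carbon, and oxidative addition of zerovalent palladium into C–I at room temperature should outpace C–Br, so only the C12–C13 bond forms with the E geometry kept.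

Step 16
Reactants: 27 seco-diene bromide
Product: 28 seco-epoxide bromide ((11S,12S)-oxirane)
Conditions: L-fructose-derived Shi ketone (cat.), KHSO5 (as 2KHSO5·KHSO4·K2SO4), K2CO3, Bu4NHSO4, MeCN/dimethoxymethane, aq. Na2B4O7/Na2EDTA buffer, 0 °C
Reagents that add atoms: potassium peroxymonosulfate, [K+].[O-]S(=O)(=O)OO
Why: Shi asymmetric epoxidation, in which the chiral dioxirane should attack only the electron-rich trisubstituted C11=C12 alkene through the spiro transition state and set C11 and C12 under catalyst control (the L-series ketone for the S,S oxirane), the bromoalkene and the hindered allylic-ether vinyl group being too electron-poor.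

Step 17
Reactants: 28 seco-epoxide bromide
Product: 30 silylated 14-membered epoxy lactone, via alkylborane 29 (not isolated)
Conditions: 9-BBN (3 equiv), THF, rt → 40 °C; H2O; then slow addition to Pd(dppf)Cl2 (cat.), AsPh3, Cs2CO3, THF/DMF/H2O, 50 °C, about 1 mM
Reagents that add atoms: none
Why: intramolecular B-alkyl Suzuki–Miyaura macrocyclisation, in which hydroboration of the only remaining vinyl group puts boron on C6 and high dilution should favour closure of the C6–C7 bond onto the E-bromoalkene with retention of geometry, the epoxide and lactone being inert to 9-BBN at this temperature.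

Step 18
Reactants: 30 silylated 14-membered epoxy lactone
Product: 31 7,8-ene precursor with free C4 hydroxyl
Conditions: Bu4NF, THF, 0 °C → rt
Reagents that add atoms: none
Why: fluoride-mediated desilylation, driven by the Si–F bond, should free the tertiary alcohol without acid that could open the trisubstituted oxirane.

Step 19
Reactants: 31 7,8-ene precursor with free C4 hydroxyl
Product: 32 target CNP0319766.1
Conditions: O2, visible light, tetraphenylporphyrin (cat.), CH2Cl2, −20 °C; no reductive work-up
Reagents that add atoms: oxygen, O=O
Why: Schenck ene reaction, in which singlet oxygen should bond to C7 and take a C19 methyl hydrogen from the more crowded side of the E-alkene so that the double bond moves to C8=C19; the C7 configuration is expected from attack on the exposed peripheral face of the macrocycle and is the least secure centre, so any C7 epimer or C8 tertiary hydroperoxide is removed by chromatography.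

**Compound list**
1 | (R)-(−)-carvone | C1[C@@H](C(C)=C)CC(=O)C(C)=C1 | starting material
2 | (1R,5R)-cis-carveol | C1[C@@H](C(C)=C)C[C@@H](O)C(C)=C1 | intermediate
3 | cis-carveol syn-epoxide (oxirane, C3 hydroxyl and C1 isopropenyl on one face) | C1[C@@H](C(C)=C)C[C@@H](O)[C@@]2(C)O[C@H]21 | intermediate
4 | C5 phenylselanyl diol (selenium trans to the C4 hydroxyl; C3–OH, C4–OH and isopropenyl cis) | C1[C@@H](C(C)=C)C[C@@H](O)[C@@](C)(O)[C@@H]1[Se]c1ccccc1 | intermediate
5 | selenoxide of 4 | C1[C@@H](C(C)=C)C[C@@H](O)[C@@](C)(O)[C@@H]1[Se](=O)c1ccccc1 | intermediate (not isolated)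
6 | p-mentha-5,8-diene-1,2-cis-diol (C5=C14 alkene; C3–OH, C4–OH and C1 isopropenyl on one face) | C=1[C@@H](C(C)=C)C[C@@H](O)[C@@](C)(O)C=1 | intermediate
7 | C16 B-alkyl-9-BBN adduct of 6 with both hydroxyls as O-(9-BBN) borinates, C15 epimers | C=1[C@@H](C(C)CB2C3CCCC2CCC3)C[C@@H](OB2C3CCCC2CCC3)[C@@](C)(OB2C3CCCC2CCC3)C=1 | intermediate (not isolated)
8 | triol (C16 primary, C3 secondary, C4 tertiary hydroxyl), C15 epimers | C=1[C@@H](C(C)CO)C[C@@H](O)[C@@](C)(O)C=1 | intermediate
9 | C16 hydroxy aldehyde, C15 epimers | C=1[C@@H](C(C)C=O)C[C@@H](O)[C@@](C)(O)C=1 | intermediate (not isolated)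
10 | bridged lactol, C15 epimers | C=1[C@@H]2C[C@@H](OC(O)C2C)[C@@](C)(O)C=1 | intermediate (not isolated)
11 | bridged hydroxy lactone (8-hydroxy-4,8-dimethyl-2-oxabicyclo[3.3.1]non-6-en-3-one skeleton), C15 epimers; the 15S member maps on to the target | C=1[C@@H]2C[C@@H](OC(=O)C2C)[C@@](C)(O)C=1 | intermediate
12 | C4 O-triethylsilyl ether of 11, C15 epimers | C=1[C@@H]2C[C@@H](OC(=O)C2C)[C@@](C)(O[Si](CC)(CC)CC)C=1 | intermediate
13 | secondary ozonide of 12 (1,2,4-trioxolane across C5 and C14) | O1OC2[C@@H]3C[C@@H](OC(=O)C3C)[C@@](C)(O[Si](CC)(CC)CC)C1O2 | intermediate (not isolated)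
14 | lactone dialdehyde (C14 aldehyde on C1, C5 aldehyde on C4), C15 epimers | O=C[C@@H]1C[C@@H](OC(=O)C1C)[C@@](C)(O[Si](CC)(CC)CC)C=O | intermediate
15 | divinyl lactone, C15 epimer mixture | C=C[C@@H]1C[C@@H](OC(=O)C1C)[C@@](C)(O[Si](CC)(CC)CC)C=C | intermediate
16 | (15S)-divinyl lactone, all-equatorial | C=C[C@@H]1C[C@@H](OC(=O)[C@H]1C)[C@@](C)(O[Si](CC)(CC)CC)C=C | intermediate
17 | 1-(trimethylsilyl)propyne | CC#C[Si](C)(C)C | starting material
18 | 1-bromo-2-butyne | CC#CCBr | starting material
19 | 3-lithio-1-(trimethylsilyl)propyne | [Li]CC#C[Si](C)(C)C | intermediate (not isolated)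
20 | 1-(trimethylsilyl)hepta-1,5-diyne | CC#CCCC#C[Si](C)(C)C | intermediate
21 | hepta-1,5-diyne | CC#CCCC#C | intermediate
22 | (E)-dimethyl(2-methylhept-1-en-5-yn-1-yl)alane | C[Al](C)/C=C(C)/CCC#CC | intermediate (not isolated)
23 | (E)-1-bromo-2-methylhept-1-en-5-yne | Br/C=C(C)/CCC#CC | intermediate
24 | alkenylzirconocene chloride from 23 (zirconium on the methyl-bearing carbon) | Br/C=C(C)/CC/C=C(C)/[Zr](Cl)(C1C=CC=C1)C1C=CC=C1 | intermediate (not isolated)
25 | (1E,5E)-1-bromo-6-iodo-2-methylhepta-1,5-diene | Br/C=C(C)/CC/C=C(C)/I | intermediate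
26 | C13 B-alkyl-9-BBN adduct of 16 | B1(CC[C@@H]2C[C@@H](OC(=O)[C@H]2C)[C@@](C)(O[Si](CC)(CC)CC)C=C)C2CCCC1CCC2 | intermediate (not isolated)
27 | seco-diene bromide (C12–C13 joined; E-bromoalkene, E-C11=C12, C5=C6 vinyl) | Br/C=C(C)/CC/C=C(C)/CC[C@@H]1C[C@@H](OC(=O)[C@H]1C)[C@@](C)(O[Si](CC)(CC)CC)C=C | intermediate
28 | seco-epoxide bromide ((11S,12S)-oxirane) | Br/C=C(C)/CC[C@@H]2O[C@@]2(C)CC[C@@H]1C[C@@H](OC(=O)[C@H]1C)[C@@](C)(O[Si](CC)(CC)CC)C=C | intermediate
29 | C6 B-alkyl-9-BBN adduct of 28 | Br/C=C(C)/CC[C@@H]2O[C@@]2(C)CC[C@@H]1C[C@@H](OC(=O)[C@H]1C)[C@@](C)(O[Si](CC)(CC)CC)CCB1C2CCCC1CCC2 | intermediate (not isolated)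
30 | silylated 14-membered epoxy lactone (E-C7=C8) | C1[C@@H]2O[C@@]2(C)CC[C@@H]2C[C@@H](OC(=O)[C@H]2C)[C@@](C)(O[Si](CC)(CC)CC)CC/C=C(\C)C1 | intermediate
31 | 7,8-ene precursor with free C4 hydroxyl | C1[C@@H]2O[C@@]2(C)CC[C@@H]2C[C@@H](OC(=O)[C@H]2C)[C@@](C)(O)CC/C=C(\C)C1 | intermediate
32 | CNP0319766.1, (1R,3R,4S,7R,11S,12S,15S)-11,12-epoxy-7-hydroperoxy-4-hydroxycembr-8(19)-en-16,3-olide | C=C1CC[C@@H]2O[C@@]2(C)CC[C@@H]2C[C@@H](OC(=O)[C@H]2C)[C@@](C)(O)CC[C@H]1OO | target

**Totals**
Total step count: 19.
Longest linear sequence: 15 steps (steps 1–10 and 15–19, from (R)-carvone); the staple branch is steps 11–14.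

**Three steps most likely to fail**

Step 19. The process at risk is poor facial selectivity of singlet oxygen at C7, together with competing abstraction of a C6 hydrogen that leads to a C8 tertiary hydroperoxide. The fallback sets out from 31 and returns at 32, and fixes C7 by reagent control. Photooxygenation of 31 as in step 19 would give the C7-epimeric secondary hydroperoxides F7, and Ac2O/pyridine added to the same flask would dehydrate them (Kornblum–DeLaMare type) to the 8(19)-en-7-one F8. Reduction with (R)-2-methyl-CBS-oxazaborolidine and catecholborane, with the alkenyl group acting as the large substituent, should give the (7S)-allylic alcohol F9. MsCl/Et3N at −40 °C would give the (7S)-mesylate F10, used cold without purification. SN2 displacement with 2-methoxyprop-2-yl hydroperoxide and CsOH·H2O in DMF at 0 °C should invert C7 to the (7R)-peroxyketal F11, and AcOH/THF/H2O would release 32.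

Step 15. The process at risk is incomplete discrimination by 9-BBN between the C13=C14 and C5=C6 vinyl groups, with some oxidative addition at the bromide as a second leak. The fallback sets out from 14 and returns at 27, and differentiates the termini before any borane is used. One equivalent of the CH2I2/Zn/Ti(OiPr)4 reagent at low temperature should methylenate only the unhindered C14 aldehyde and give the vinyl aldehyde F1. Excess 9-BBN would then hydroborate the single vinyl group and reduce the neopentyl aldehyde, giving the bis-boron adduct F2. Coupling of F2 with 25 under the conditions of step 15 should give the primary alcohol F3 after work-up. Dess–Martin oxidation would give the aldehyde F4, and a second Takai methylenation the seco-diene bromide epimer mixture F5. DBU equilibration as in step 10 then gives 27.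

Step 17. The process at risk is slow hydroboration of the vinyl group next to the quaternary silyloxy carbon, followed by intermolecular coupling or protodeboronation during ring closure. The fallback sets out from 28 and returns at 30, and forms the same C6–C7 bond without boron. An intramolecular Heck reaction (Pd(OAc)2, Bu4NCl, K2CO3, DMF, 70 °C, high dilution) of the bromoalkene onto the terminal carbon of the vinyl group should give the macrocyclic (5E,7E)-diene F6. Diimide from 2-nitrobenzenesulfonylhydrazide and Et3N should then reduce the disubstituted C5=C6 bond faster than the trisubstituted C7=C8 bond and give 30.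

**Further compounds**
F1 | step 15 | vinyl aldehyde (C13=C14 vinyl, C5 aldehyde), C15 epimers | C=C[C@@H]1C[C@@H](OC(=O)C1C)[C@@](C)(O[Si](CC)(CC)CC)C=O
F2 | step 15 | bis-boron adduct (C13 B-alkyl-9-BBN, C5 O-(9-BBN) borinate), C15 epimers | C(C[C@@H]1C[C@@H](OC(=O)C1C)[C@@](C)(O[Si](CC)(CC)CC)COB1C2CCCC1CCC2)B1C2CCCC1CCC2
F3 | step 15 | coupled primary alcohol (C5 hydroxymethyl), C15 epimers | Br/C=C(C)/CC/C=C(C)/CC[C@@H]1C[C@@H](OC(=O)C1C)[C@@](C)(O[Si](CC)(CC)CC)CO
F4 | step 15 | coupled C5 aldehyde, C15 epimers | Br/C=C(C)/CC/C=C(C)/CC[C@@H]1C[C@@H](OC(=O)C1C)[C@@](C)(O[Si](CC)(CC)CC)C=O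
F5 | step 15 | seco-diene bromide, C15 epimer mixture | Br/C=C(C)/CC/C=C(C)/CC[C@@H]1C[C@@H](OC(=O)C1C)[C@@](C)(O[Si](CC)(CC)CC)C=C
F6 | step 17 | silylated macrocyclic (5E,7E)-diene | C1[C@@H]2O[C@@]2(C)CC[C@@H]2C[C@@H](OC(=O)[C@H]2C)[C@@](C)(O[Si](CC)(CC)CC)/C=C/C=C(\C)C1
F7 | step 19 | 7-hydroperoxide as C7 epimer mixture | C=C1CC[C@@H]2O[C@@]2(C)CC[C@@H]2C[C@@H](OC(=O)[C@H]2C)[C@@](C)(O)CCC1OO
F8 | step 19 | 8(19)-en-7-one | C=C1CC[C@@H]2O[C@@]2(C)CC[C@@H]2C[C@@H](OC(=O)[C@H]2C)[C@@](C)(O)CCC1=O
F9 | step 19 | (7S)-allylic alcohol | C=C1CC[C@@H]2O[C@@]2(C)CC[C@@H]2C[C@@H](OC(=O)[C@H]2C)[C@@](C)(O)CC[C@@H]1O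
F10 | step 19 | (7S)-mesylate | C=C1CC[C@@H]2O[C@@]2(C)CC[C@@H]2C[C@@H](OC(=O)[C@H]2C)[C@@](C)(O)CC[C@@H]1OS(C)(=O)=O
F11 | step 19 | (7R)-2-methoxyprop-2-yl peroxyketal | C=C1CC[C@@H]2O[C@@]2(C)CC[C@@H]2C[C@@H](OC(=O)[C@H]2C)[C@@](C)(O)CC[C@H]1OOC(C)(C)OC
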